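**Retrosynthetic overview**

1. The target is an isoflavone. Ring C (O1, C2, C3, C4, C4a, C8a) has its C4 carbonyl on ring A and carries the 2,3,4-trimethoxyphenyl ring B on C3. Adding water across C2=C3 in the retrosynthetic direction (OH on C3) makes C3–C4 an acyloin. The route rests on this pair of neighbouring, carbonyl-derived carbons.
2. Key disconnection C3–C4: C4 is an aryl aldehyde carbon and C3 an aryl ketone carbon, so both are electrophilic. The bond is therefore made by carbene umpolung of the aldehyde within a keto aldehyde tethered through O1–C2H2. This closes ring C, the only ring formed, since rings A and B are bought.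
3. The O1–C2 bond comes from O-alkylation of a ring A salicylaldehyde with the α-bromo ketone of ring B.
4. Ring A: prenyl is placed between the two MOM ethers of a mirror-symmetric phloroglucinol derivative by directed lithiation. The two carbons ortho to the third oxygen are then equivalent, so formylation puts prenyl at C6 and not at C8.
5. End game: loss of water across C2–C3, then removal of the two MOM groups.

Key step: step 8

Remark: the target has no stereocentre and its alkene ends in two methyl groups, so no configuration has to be set. Isoflavone numbering (O1, C2, C3, C4, C4a, C5 to C8, C8a) is used for the atoms of ring C and ring A.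

**Route**

Step 1
Reactants: 1 phloroglucinol (benzene-1,3,5-triol)
Product: 2 3,5-bis(methoxymethoxy)phenol
Conditions: MOMCl (2.0 equiv), i-Pr2NEt (2.2 equiv), DMF, 0 °C to rt; chromatography
Reagents that add atoms: chloromethyl methyl ether (MOMCl), COCCl
Why: O-Alkylation of a phenol with an α-chloro ether (MOM acetal formation) is fast and goes on oxygen, and because the three OH groups of 1 are equivalent the bis-ether 2 is one defined compound, taken by chromatography from a statistical mixture whose mono- and tris-ethers differ clearly in polarity and can be recycled.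

Step 2
Reactants: 2 3,5-bis(methoxymethoxy)phenol
Product: 3 [3,5-bis(methoxymethoxy)phenoxy]tri(propan-2-yl)silane
Conditions: TIPSCl (1.2 equiv), imidazole (2 equiv), DMF, rt
Reagents that add atoms: chlorotri(propan-2-yl)silane (TIPSCl), CC(C)[Si](Cl)(C(C)C)C(C)C
Why: Imidazole-promoted silylation of the last phenol removes the acidic proton before the lithiation, and the bulky, poorly coordinating TIPS ether resists n-BuLi and shields the two ring carbons next to it.

Step 3
Reactants: 3 [3,5-bis(methoxymethoxy)phenoxy]tri(propan-2-yl)silane; 4 prenyl bromide (1-bromo-3-methylbut-2-ene)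
Product: 6 [3,5-bis(methoxymethoxy)-4-(3-methylbut-2-enyl)phenoxy]tri(propan-2-yl)silane, via aryllithium 5 (not isolated)
Conditions: n-BuLi (1.15 equiv), THF, 0 °C, 1 h; CuBr·SMe2 (10 mol %), then 4 (1.3 equiv), −78 °C to rt
Reagents that add atoms: none
Why: Directed ortho-metalation takes place at the ring carbon between the two chelating MOM ethers, the most acidic and the only unshielded site, to give 5, and copper-assisted SN2 allylation of 5 at the primary carbon of 4 should deliver the linear prenyl group.

Step 4
Reactants: 6 [3,5-bis(methoxymethoxy)-4-(3-methylbut-2-enyl)phenoxy]tri(propan-2-yl)silane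
Product: 7 3,5-bis(methoxymethoxy)-4-(3-methylbut-2-enyl)phenol
Conditions: TBAF (1.1 equiv), AcOH (1.1 equiv), THF, 0 °C
Reagents that add atoms: none
Why: Fluoride-induced desilylation is driven by the strong Si–F bond and the good phenoxide leaving group, and the acetic acid buffer keeps the medium near neutral so that the MOM acetals and the alkene are untouched.

Step 5
Reactants: 7 3,5-bis(methoxymethoxy)-4-(3-methylbut-2-enyl)phenol
Product: 8 2-hydroxy-4,6-bis(methoxymethoxy)-5-(3-methylbut-2-enyl)benzaldehyde (CHO on C1 between OH on C2 and OMOM on C6; prenyl on C5 between the two OMOM groups; H on C3)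
Conditions: MgCl2 (anhydrous, 2 equiv), Et3N (4 equiv), (CH2O)n (6 equiv), THF, reflux; sat. aq NH4Cl work-up
Reagents that add atoms: paraformaldehyde (reacts as formaldehyde), C=O
Why: In the Casnati–Skattebøl ortho-formylation magnesium holds the phenoxide oxygen and formaldehyde together, so that C–C bond formation occurs only ortho to the free OH and a second formaldehyde accepts hydride to give the aldehyde, and since the two ortho carbons of 7 are mirror images of each other only one regioisomer can form, with prenyl between the two MOM ethers and para to the OH.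

Step 6
Reactants: 9 2',3',4'-trimethoxyacetophenone (1-(2,3,4-trimethoxyphenyl)ethanone)
Product: 10 2-bromo-1-(2,3,4-trimethoxyphenyl)ethanone
Conditions: CuBr2 (2.1 equiv), EtOAc/CHCl3 1:1, reflux
Reagents that add atoms: CuBr2, [Cu+2].[Br-].[Br-]
Why: α-Bromination of an aryl methyl ketone with CuBr2 runs through the copper-bound enol, stops at the monobromide and, unlike Br2, should leave the electron-rich trimethoxyphenyl ring unbrominated.

Step 7
Reactants: 8 2-hydroxy-4,6-bis(methoxymethoxy)-5-(3-methylbut-2-enyl)benzaldehyde; 10 2-bromo-1-(2,3,4-trimethoxyphenyl)ethanone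
Product: 11 4,6-bis(methoxymethoxy)-5-(3-methylbut-2-enyl)-2-[2-oxo-2-(2,3,4-trimethoxyphenyl)ethoxy]benzaldehyde
Conditions: K2CO3 (1.5 equiv), acetone, rt, worked up as soon as 8 is consumed
Reagents that add atoms: none
Why: In this Williamson ether synthesis the only free OH of 8 displaces bromide from the very reactive phenacyl-type bromide by SN2, and a mild base at room temperature together with the poorly electrophilic trioxygenated aldehyde should keep 11 from going on to a 2-aroylbenzofuran by aldol condensation (the Rap–Stoermer course).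

Step 8
Reactants: 11 4,6-bis(methoxymethoxy)-5-(3-methylbut-2-enyl)-2-[2-oxo-2-(2,3,4-trimethoxyphenyl)ethoxy]benzaldehyde
Product: 13 3-hydroxy-5,7-bis(methoxymethoxy)-6-(3-methylbut-2-enyl)-3-(2,3,4-trimethoxyphenyl)chroman-4-one (racemic at C3), via enaminol 12 (not isolated)
Conditions: 3-benzyl-5-(2-hydroxyethyl)-4-methylthiazolium chloride (20 mol %), Et3N (50 mol %), degassed EtOH (0.05 M), 70 °C, Ar
Reagents that add atoms: none
Why: Et3N deprotonates the thiazolium salt, the carbene adds to the formyl carbon of 11, and a proton shift gives the enaminol 12, in which the former aldehyde carbon (C4) is nucleophilic. This carbon attacks the tethered aryl ketone carbon (C3), and collapse of the adduct releases the carbene and leaves the C4 ketone beside the new tertiary C3 alcohol. The reaction type is the carbene-catalysed intramolecular crossed aldehyde–ketone benzoin reaction, which is known for 2-(2-oxoalkoxy)benzaldehydes and gives 3-hydroxychroman-4-ones. Ring C closes in the 6-exo-trig mode, with C4, C4a, C8a, O1, C2 and C3 in the ring and the ketone oxygen outside it. The C3 stereocentre is set without control because the catalyst is achiral, so 13 is a racemate, which is acceptable since step 9 makes C3 trigonal again. The step needs the crossed closure to beat both homo-benzoin coupling and amine-mediated aldol closure of the O–CH2–C=O unit onto the aldehyde: the short tether, the dilution and the two ortho oxygens that hinder dimerisation secure the first, and the weak base and the poorly electrophilic aldehyde secure the second, while the oxygen that carries the ketone arm fixes the ring fusion.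

Step 9
Reactants: 13 3-hydroxy-5,7-bis(methoxymethoxy)-6-(3-methylbut-2-enyl)-3-(2,3,4-trimethoxyphenyl)chroman-4-one
Product: 15 5,7-bis(methoxymethoxy)-6-(3-methylbut-2-enyl)-3-(2,3,4-trimethoxyphenyl)-4H-chromen-4-one, via chlorosulfite ester 14 (not isolated)
Conditions: SOCl2 (1.5 equiv), pyridine, 0 °C to rt
Reagents that add atoms: none
Why: This is a β-elimination (dehydration) of a tertiary benzylic alcohol through its chlorosulfite, in which the C2 hydrogens are the only β-hydrogens, so that loss of SO2 and HCl can only give C2=C3, driven by formation of the conjugated 4-pyranone, which erases the C3 stereocentre in a basic medium that MOM ethers and the prenyl alkene tolerate.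

Step 10
Reactants: 15 5,7-bis(methoxymethoxy)-6-(3-methylbut-2-enyl)-3-(2,3,4-trimethoxyphenyl)-4H-chromen-4-one
Product: 16 5,7-dihydroxy-6-(3-methylbut-2-enyl)-3-(2,3,4-trimethoxyphenyl)-4H-chromen-4-one (target)
Conditions: 3 M aq HCl (10 vol %), MeOH, 45 °C, monitored; NaHCO3 quench as soon as the 7-O-MOM ether is gone
Reagents that add atoms: none
Why: In this acid-catalysed acetal cleavage (transacetalisation to methanol) a protonated MOM ether loses a stabilised oxocarbenium ion much faster than dilute acid protonates the trisubstituted alkene, so both phenols should be freed before prenyl can close onto O5 or O7, while the aryl methyl ethers and the pyranone are inert.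

**Compound list**

1 | phloroglucinol (benzene-1,3,5-triol) | Oc1cc(O)cc(O)c1 | starting material
2 | 3,5-bis(methoxymethoxy)phenol | COCOc1cc(O)cc(OCOC)c1 | intermediate
3 | [3,5-bis(methoxymethoxy)phenoxy]tri(propan-2-yl)silane | COCOc1cc(OCOC)cc(O[Si](C(C)C)(C(C)C)C(C)C)c1 | intermediate
4 | prenyl bromide (1-bromo-3-methylbut-2-ene) | CC(C)=CCBr | starting material
5 | {2,6-bis(methoxymethoxy)-4-[tri(propan-2-yl)silyloxy]phenyl}lithium (not isolated) | COCOc1cc(O[Si](C(C)C)(C(C)C)C(C)C)cc(OCOC)c1[Li] | intermediate
6 | [3,5-bis(methoxymethoxy)-4-(3-methylbut-2-enyl)phenoxy]tri(propan-2-yl)silane | COCOc1cc(O[Si](C(C)C)(C(C)C)C(C)C)cc(OCOC)c1CC=C(C)C | intermediate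
7 | 3,5-bis(methoxymethoxy)-4-(3-methylbut-2-enyl)phenol | COCOc1cc(O)cc(OCOC)c1CC=C(C)C | intermediate
8 | 2-hydroxy-4,6-bis(methoxymethoxy)-5-(3-methylbut-2-enyl)benzaldehyde | O=Cc1c(O)cc(OCOC)c(CC=C(C)C)c1OCOC | intermediate
9 | 2',3',4'-trimethoxyacetophenone | CC(=O)c1ccc(OC)c(OC)c1OC | starting material
10 | 2-bromo-1-(2,3,4-trimethoxyphenyl)ethanone | O=C(CBr)c1ccc(OC)c(OC)c1OC | intermediate
11 | 4,6-bis(methoxymethoxy)-5-(3-methylbut-2-enyl)-2-[2-oxo-2-(2,3,4-trimethoxyphenyl)ethoxy]benzaldehyde | O=Cc1c(OCC(=O)c2ccc(OC)c(OC)c2OC)cc(OCOC)c(CC=C(C)C)c1OCOC | intermediate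
12 | catalyst-bound enaminol: [3-benzyl-5-(2-hydroxyethyl)-4-methylthiazol-2(3H)-ylidene](aryl)methanol, aryl = ring A of 11 (not isolated; alkene geometry undefined) | OC(=C1SC(CCO)=C(C)N1Cc1ccccc1)c1c(OCC(=O)c2ccc(OC)c(OC)c2OC)cc(OCOC)c(CC=C(C)C)c1OCOC | intermediate
13 | 3-hydroxy-5,7-bis(methoxymethoxy)-6-(3-methylbut-2-enyl)-3-(2,3,4-trimethoxyphenyl)chroman-4-one (racemate, C3 left undefined) | COCOc1cc2OCC(O)(c3ccc(OC)c(OC)c3OC)C(=O)c2c(OCOC)c1CC=C(C)C | intermediate
14 | chlorosulfite ester of 13 at the C3 oxygen (racemate, not isolated) | COCOc1cc2OCC(OS(=O)Cl)(c3ccc(OC)c(OC)c3OC)C(=O)c2c(OCOC)c1CC=C(C)C | intermediate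
15 | 5,7-bis(methoxymethoxy)-6-(3-methylbut-2-enyl)-3-(2,3,4-trimethoxyphenyl)-4H-chromen-4-one | COCOc1cc2occ(-c3ccc(OC)c(OC)c3OC)c(=O)c2c(OCOC)c1CC=C(C)C | intermediate
16 | 5,7-dihydroxy-6-(3-methylbut-2-enyl)-3-(2,3,4-trimethoxyphenyl)-4H-chromen-4-one (no stereocentre) | COc1ccc(-c2coc3cc(O)c(CC=C(C)C)c(O)c3c2=O)c(OC)c1OC | target

**Step count**

Total step count: 10.
Longest linear sequence: 9 steps from phloroglucinol (steps 1, 2, 3, 4, 5, 7, 8, 9, 10). Step 6 is a one-step branch.

**Steps most likely to fail**

**1. Step 8.**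
- What may go wrong: the carbene may add only sluggishly to an aldehyde that is flanked by two ortho oxygens and deactivated by three donor oxygens. The enaminol may also close slowly on a ketone that is itself deactivated by its ortho and para methoxy groups. Over a long reaction time, amine-mediated enolisation of the O–CH2–C=O unit with aldol condensation onto the aldehyde, or air oxidation of the enaminol, would then consume the substrate.
- Fallback (sets out from 8, returns at 15): C3–C4 is made with normal polarity and C2 is added last as a one-carbon unit.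
  - Commercial 2,3,4-trimethoxybenzyl chloride and Mg (THF, 0 °C, slow addition) give 2,3,4-trimethoxybenzylmagnesium chloride F1.
  - F1 (2.2 equiv) adds to the aldehyde of 8 to give racemic 2-[1-hydroxy-2-(2,3,4-trimethoxyphenyl)ethyl]-3,5-bis(methoxymethoxy)-4-(3-methylbut-2-enyl)phenol F2.
  - MnO2 in CH2Cl2 oxidises the benzylic alcohol to the deoxybenzoin 1-[2-hydroxy-4,6-bis(methoxymethoxy)-5-(3-methylbut-2-enyl)phenyl]-2-(2,3,4-trimethoxyphenyl)ethanone F3.
  - N,N-Dimethylformamide dimethyl acetal in toluene at 90 °C condenses at the activated CH2 to give the enaminone F4. The ortho phenol closes onto F4 with loss of the amine, which gives 15.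

**2. Step 10.**
- What may go wrong: protonation of the trisubstituted alkene may compete with the slower cleavage of the 7-O-MOM ether. The tertiary cation would then be trapped by the freed O5 or O7 phenol (closure to a dimethylchroman ring) or by the solvent.
- Fallback (sets out from 3 through aryllithium 5, returns at 16): an allyl group, whose monosubstituted alkene dilute acid does not protonate, stands in for prenyl until the phenols are free.
  - Aryllithium 5 is quenched with allyl bromide to give [4-allyl-3,5-bis(methoxymethoxy)phenoxy]tri(propan-2-yl)silane F5.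
  - The conditions of steps 4, 5, 7, 8 and 9 then lead through 4-allyl-3,5-bis(methoxymethoxy)phenol F6 and 5-allyl-2-hydroxy-4,6-bis(methoxymethoxy)benzaldehyde F7.
  - They continue through 5-allyl-4,6-bis(methoxymethoxy)-2-[2-oxo-2-(2,3,4-trimethoxyphenyl)ethoxy]benzaldehyde F8 and its catalyst-bound enaminol F9.
  - Next come racemic 6-allyl-3-hydroxy-5,7-bis(methoxymethoxy)-3-(2,3,4-trimethoxyphenyl)chroman-4-one F10 and its chlorosulfite ester F11, which lead to 6-allyl-5,7-bis(methoxymethoxy)-3-(2,3,4-trimethoxyphenyl)-4H-chromen-4-one F12.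
  - HCl in MeOH frees 6-allyl-5,7-dihydroxy-3-(2,3,4-trimethoxyphenyl)-4H-chromen-4-one F13.
  - Olefin cross-metathesis with excess 2-methylbut-2-ene (second-generation Grubbs catalyst, 5 mol %, CH2Cl2, 40 °C) turns allyl into prenyl under neutral conditions and gives 16.

**3. Step 7.**
- What may go wrong: after the O-alkylation, carbonate may deprotonate the doubly activated O–CH2–C=O group. The enolate may then close on the neighbouring aldehyde, and loss of water would aromatise the adduct irreversibly to a benzofuran, so that the keto aldehyde does not accumulate.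
- Fallback (sets out from 10 and 8, returns at 11): the arm is attached at the alcohol oxidation level, where no enolisable CH2 exists, and the ketone is unveiled without base.
  - NaBH4 (MeOH, 0 °C) reduces 10 to racemic 2-bromo-1-(2,3,4-trimethoxyphenyl)ethanol F14.
  - K2CO3 in MeOH closes F14 to racemic 2-(2,3,4-trimethoxyphenyl)oxirane F15.
  - The phenoxide of 8 (Cs2CO3, DMF, 70 °C) opens F15 at its CH2 terminus to give racemic 2-[2-hydroxy-2-(2,3,4-trimethoxyphenyl)ethoxy]-4,6-bis(methoxymethoxy)-5-(3-methylbut-2-enyl)benzaldehyde F16.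
  - Dess–Martin periodinane buffered with NaHCO3 (CH2Cl2, rt) oxidises the secondary alcohol to 11.

**Further compounds**

F1 | step 8 | 2,3,4-trimethoxybenzylmagnesium chloride | COc1ccc(C[Mg]Cl)c(OC)c1OC
F2 | step 8 | 2-[1-hydroxy-2-(2,3,4-trimethoxyphenyl)ethyl]-3,5-bis(methoxymethoxy)-4-(3-methylbut-2-enyl)phenol (racemate) | OC(Cc1ccc(OC)c(OC)c1OC)c1c(O)cc(OCOC)c(CC=C(C)C)c1OCOC
F3 | step 8 | 1-[2-hydroxy-4,6-bis(methoxymethoxy)-5-(3-methylbut-2-enyl)phenyl]-2-(2,3,4-trimethoxyphenyl)ethanone | O=C(Cc1ccc(OC)c(OC)c1OC)c1c(O)cc(OCOC)c(CC=C(C)C)c1OCOC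
F4 | step 8 | 3-(dimethylamino)-1-[2-hydroxy-4,6-bis(methoxymethoxy)-5-(3-methylbut-2-enyl)phenyl]-2-(2,3,4-trimethoxyphenyl)prop-2-en-1-one (not isolated, alkene geometry undefined) | CN(C)C=C(C(=O)c1c(O)cc(OCOC)c(CC=C(C)C)c1OCOC)c1ccc(OC)c(OC)c1OC
F5 | step 10 | [4-allyl-3,5-bis(methoxymethoxy)phenoxy]tri(propan-2-yl)silane | COCOc1cc(O[Si](C(C)C)(C(C)C)C(C)C)cc(OCOC)c1CC=C
F6 | step 10 | 4-allyl-3,5-bis(methoxymethoxy)phenol | COCOc1cc(O)cc(OCOC)c1CC=C
F7 | step 10 | 5-allyl-2-hydroxy-4,6-bis(methoxymethoxy)benzaldehyde | O=Cc1c(O)cc(OCOC)c(CC=C)c1OCOC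
F8 | step 10 | 5-allyl-4,6-bis(methoxymethoxy)-2-[2-oxo-2-(2,3,4-trimethoxyphenyl)ethoxy]benzaldehyde | O=Cc1c(OCC(=O)c2ccc(OC)c(OC)c2OC)cc(OCOC)c(CC=C)c1OCOC
F9 | step 10 | catalyst-bound enaminol of F8 (not isolated, alkene geometry undefined) | OC(=C1SC(CCO)=C(C)N1Cc1ccccc1)c1c(OCC(=O)c2ccc(OC)c(OC)c2OC)cc(OCOC)c(CC=C)c1OCOC
F10 | step 10 | 6-allyl-3-hydroxy-5,7-bis(methoxymethoxy)-3-(2,3,4-trimethoxyphenyl)chroman-4-one (racemate) | COCOc1cc2OCC(O)(c3ccc(OC)c(OC)c3OC)C(=O)c2c(OCOC)c1CC=C
F11 | step 10 | chlorosulfite ester of F10 (racemate, not isolated) | COCOc1cc2OCC(OS(=O)Cl)(c3ccc(OC)c(OC)c3OC)C(=O)c2c(OCOC)c1CC=C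
F12 | step 10 | 6-allyl-5,7-bis(methoxymethoxy)-3-(2,3,4-trimethoxyphenyl)-4H-chromen-4-one | COCOc1cc2occ(-c3ccc(OC)c(OC)c3OC)c(=O)c2c(OCOC)c1CC=C
F13 | step 10 | 6-allyl-5,7-dihydroxy-3-(2,3,4-trimethoxyphenyl)-4H-chromen-4-one | COc1ccc(-c2coc3cc(O)c(CC=C)c(O)c3c2=O)c(OC)c1OC
F14 | step 7 | 2-bromo-1-(2,3,4-trimethoxyphenyl)ethanol (racemate) | OC(CBr)c1ccc(OC)c(OC)c1OC
F15 | step 7 | 2-(2,3,4-trimethoxyphenyl)oxirane (racemate) | COc1ccc(C2CO2)c(OC)c1OC
F16 | step 7 | 2-[2-hydroxy-2-(2,3,4-trimethoxyphenyl)ethoxy]-4,6-bis(methoxymethoxy)-5-(3-methylbut-2-enyl)benzaldehyde (racemate) | O=Cc1c(OCC(O)c2ccc(OC)c(OC)c2OC)cc(OCOC)c(CC=C(C)C)c1OCOC
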